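The earlier runs and the new flask stem from a simulated flask with constants of no real substance.

The vessel was closed, stirred and isothermal, and three runs showed it at one substrate charge with the partner charge rising.

| flask | substrate | partner | catalyst | remark | time |
|---|---|---|---|---|---|
| birch | 0.040 M | 0.032 M | 0.40 mM | run made earlier |  |
| alder | 0.040 M | 0.072 M | 0.40 mM | run made earlier |  |
| cedar | 0.040 M | 0.14 M | 0.40 mM | run made earlier |  |
| dawn | 0.040 M | 0.0800 M | 0.40 mM |  | 8.0 min |
| summer | 0.040 M | 0.160 M | 0.40 mM |  | 8.0 min |
| spring | 0.040 M | 0.0400 M | 0.40 mM |  | 8.0 min |

| run | time / min | target / % | substrate / % |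
|---|---|---|---|
| birch | 1.00 | 30 | 71 |
| birch | 2.50 | 33 | 62 |
| birch | 3.00 | 32 | 58 |
| birch | 5.00 | 32 | 52 |
| birch | 6.00 | 34 | 48 |
| alder | 0.417 | 34 | 65 |
| alder | 0.833 | 50 | 47 |
| alder | 1.50 | 57 | 36 |
| alder | 3.00 | 68 | 24 |
| alder | 6.00 | 63 | 19 |
| cedar | 1.00 | 81 | 16 |
| cedar | 2.50 | 90 | 6 |
| cedar | 3.00 | 89 | 3 |
| cedar | 5.00 | 88 | 3 |
| cedar | 6.00 | 88 | 0 |

(each reading ± 1.5 percentage points)

1. which of the two there is more of at the end, dawn (target / isomer of the product)
2. which of the two there is more of at the end, summer (target / isomer of the product)
3. which of the two there is more of at the end, spring (target / isomer of the product)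
4. target at the end, in percent of the substrate charged, dawn
5. target at the end, in percent of the substrate charged, summer
6. target at the end, in percent of the substrate charged, spring

- the numbers in the tables scatter with a standard deviation of 1.5 percentage points
- a reading or a percentage of target counts all its forms, free or not

Where did target stop? In birch it read 33% at 2.50 min and 34% at 6.00 min, while substrate fell from 62% to 48%. So substrate went on and target stood. Read at 2.50 min, birch had 2.42 moles of partner charged per mole of target. I called this the partner price. Alder, at its top reading, gave 2.65.

What did the price allow? I priced spring from birch, its nearest run, and got a ceiling of 41.3%. I priced dawn from alder and got 75.6%. Summer, at the birch price, came to 165%, which is over the charge, so I took substrate as the limiting reagent there. I let cedar's 89% stand for summer.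

Did the ceiling last? Alder fell from 68% to 63% between 3.00 min and 6.00 min. Birch showed no such fall beyond the scatter, so this rested on one pair of readings. Carried on to 8.0 min, that fall left a factor of 0.880. My figures were 36.3% for spring and 66.5% for dawn.

Which led? Birch's balance lacked 18.0% at 6.00 min, which covers isomer of the product and whatever else went unread. Scaled to 8.0 min, that is 24.0%, less than my spring target, so I put target ahead there. I put it ahead in dawn and summer too.

The forecast named target in all three, with 68% for dawn, 90% for summer and 41% for spring. Its ground was a birch plateau “close to the 40% expected if each target ties up a second partner”. For spring, my figure was lower than its figure.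

The flasks gave 67.4% in dawn, 88.7% in summer and 35.7% in spring. Target stood above isomer of the product in each, and spring held 12.3% isomer of the product.

    substrate + partner ⇌ target (K = 39.0 M⁻¹, k = 18.6 M⁻¹ min⁻¹)
    substrate + partner ⇌ isomer of the product (K = 5040 M⁻¹, k = 0.910 M⁻¹ min⁻¹)
    target + catalyst ⇌ isomer of the product + catalyst, rate k3*[catalyst]*[target] forward; the back reaction follows from the equilibrium constant (k = 159 M⁻¹ min⁻¹)
    substrate + target → side product (k = 2.78 M⁻¹ min⁻¹)
    partner + target ⇌ idle adduct, settled at all times (K = 140 M⁻¹)

The neighbour was spring stopped at 2.0 min. The birch price gave it a ceiling of 41.3%, and it held 40.2% target, a price of 2.49. Counted within that target, idle adduct stood at 25.1% of the substrate charged, and 30% of the partner was still free. Spring itself held 40.6% target at 4.00 min. At 8.00 min its price had risen to 2.80, with idle adduct at 20.8% of the substrate charged and 40% of the substrate still there.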